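In a one-step world both mirror-image substrates run on the same clock: whatever slows the catalyst or the partner slows both equally, so the ratio of their log losses stays fixed however the rate stalls. That ratio is the selectivity factor s.

| flask | left-handed substrate | right-handed substrate | partner | free catalyst | impurity | added ligand | remark | time |
|---|---|---|---|---|---|---|---|---|
| zeta | 0.10 M | 0.10 M | 0.20 M | 10 mM | 2.4 mM | 19 mM | run made earlier |  |
| delta | 0.15 M | 0.15 M | 0.20 M | 10 mM | 2.4 mM | 19 mM | run made earlier |  |
| epsilon | 0.20 M | 0.20 M | 0.20 M | 20 mM | 2.4 mM | 19 mM | run made earlier |  |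
| flask | 0.20 M | 0.20 M | 0.200 M | 10 mM | 2.4 mM | 19 mM |  | 10 d |

| run | time / d | right-handed substrate / % | left-handed substrate / % |
|---|---|---|---|
| zeta | 1.67 | 39.4 | 31.2 |
| zeta | 4.00 | 35.8 | 27.4 |
| zeta | 8.00 | 35.0 | 26.2 |
| zeta | 12.0 | 34.1 | 24.6 |
| delta | 3.00 | 37.7 | 30.9 |
| delta | 6.00 | 37.0 | 28.6 |
| delta | 10.0 | 36.0 | 26.7 |
| delta | 12.0 | 35.8 | 27.4 |
| epsilon | 1.67 | 34.8 | 25.3 |
| epsilon | 4.00 | 32.8 | 23.4 |
| epsilon | 8.00 | 31.9 | 22.9 |
| epsilon | 12.0 | 31.7 | 22.2 |

(each reading ± 0.5 percentage points)

- free catalyst is single-handed; left-handed substrate and right-handed substrate are mirror images of each other, charged as a racemate, each of them at the stated concentration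

- whether the excess of right-handed substrate over left-handed substrate among what is left of the two reaches 80% by 10 d (no / yes)
- the highest excess of right-handed substrate over left-handed substrate among what is left of the two up to 10 d

The zeta run gives s = 1.85 at 12.0 d, and the epsilon run, with twice the catalyst, gives 1.78. Yet here is the oddity: by that reading the left-handed substrate goes nearly twice as fast, and the excess of right-handed substrate read in zeta at 12.0 d is a mere 16.2%.

Take m, the share of the two substrates still left, and you can reckon it. Then c(left-handed substrate)/c(right-handed substrate) = m^n, with the split exponent n = 2(s−1)/(s+1) = 0.598. Strictly m is the geometric mean of the two remainders, so try the plain mean: zeta's 58.7% gives an excess of 15.8%, close to the reading.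

Now the flask. If each substrate turned over takes one partner, the partner is the limiting reagent and m stays above 50.0%, so by this estimate the excess in the flask stays under about 20.4%. An excess of 80% asks for m = 2.54%, less than that. My answer is no; the rule stops at this ceiling. The forecast answers no and puts the top at 12.3% “It rises steadily, so the peak falls at 10 d, far below 80%.”

The simulated flask answers no, with a top of 12.0%.

    2 partner → self-condensation product (k = 0.0310 M⁻¹ h⁻¹)
    partner + free catalyst + right-handed substrate → free catalyst + right-handed product (k = 12.0 M⁻² h⁻¹)
    free catalyst + impurity → spent catalyst (k = 200 M⁻¹ h⁻¹)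
    free catalyst + added ligand ⇌ idle complex (K = 1100 M⁻¹, k = 2.40 M⁻¹ h⁻¹)
    partner + free catalyst + left-handed substrate → free catalyst + left-handed product (k = 22.0 M⁻² h⁻¹)

By 10.0 d the flask has 33.3% of its two substrates reacted, and the split exponent turns that into an excess of 12.0%. The neighbour charged with 0.50 M of partner keeps m = 41.1% at its end; there the exponent gives 26.0%, and that flask's top stands at 26.6%.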